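The numbers in the tables come from a simulation with constants of no real substance; scatter was added.

**What was asked**

| flask | left-handed substrate | right-handed substrate | gas | precatalyst | remark | time |
|---|---|---|---|---|---|---|
| elm | 1.4 M | 1.4 M | 34 mM (held) | 2 mM | run made earlier |  |
| alder | 2.2 M | 2.2 M | 34 mM (held) | 2 mM | run made earlier |  |
| flask | 1.0 M | 1.0 M | 34 mM (held) | 2.0 mM |  | 12 min |

- elm (time / min: right-handed substrate / %, left-handed substrate / %, left-handed product / %): 0.500: 51, 43, 8; 1.00: 47, 26, 25; 1.50: 48, 13, 35; 2.50: 41, 3, 48; 4.00: 30, 2, 50; 8.00: 12, 1, 48
- alder (time / min: right-handed substrate / %, left-handed substrate / %, left-handed product / %): 0.500: 48, 44, 5; 1.33: 47, 26, 24; 2.50: 44, 10, 38; 4.00: 38, 1, 51; 6.00: 28, 0, 49; 8.00: 17, 0, 52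

(scatter of a reading: 1.5 percentage points)

- free catalyst is single-handed; left-handed substrate and right-handed substrate are mirror images of each other, charged as a racemate, each of them at the stated concentration
- at the start none of partner is dissolved
- steps under discussion: free catalyst + left-handed substrate <-> catalyst intermediate A; free catalyst + right-handed substrate <-> catalyst intermediate B; partner + catalyst intermediate A -> free catalyst + left-handed product; partner + precatalyst -> free catalyst + spent reagent; partner + catalyst intermediate B -> free catalyst + right-handed product; gas <-> partner

- whether the excess of right-handed substrate over left-handed substrate among what is left of the two reaches 80 % by 12 min (yes / no)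
- the highest excess of right-handed substrate over left-handed substrate among what is left of the two up to 12 min

**The reckoning**

1. I began in a one-step world, where each substrate falls first-order and the catalyst prefers the left-handed one. There, the selectivity factor s, the logarithm of the fraction of its own charge left of left-handed substrate divided by the same logarithm for right-handed substrate, stays constant. Each substrate's charge was 0.5 of both together.

2. The alder readings of both substrates at 2.50 min gave s = 12.6.

3. An excess of 80 % in the flask means [left-handed substrate]/[right-handed substrate] = 0.111. With equal charges, that ratio is the right-handed fraction raised to s minus 1. So I reckoned the level of right-handed substrate at that excess as 41.4 % of both charged.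

4. The weak link was the denominator: right-handed substrate had fallen by 6 percentage points, against a scatter of 1.5 points. I reforged it by pooling the logarithms with elm at 2.50 min, which gave a reading of 13.6 for the selectivity factor. I carried this reading to the flask, and my reckoned level became 42.0 %.

5. By 4.00 min, elm and alder read 30 % and 38 %, both below that level; the flask had a smaller charge than either and a longer time than that, so I committed to yes for the flask. At 8.00 min they read 12 % and 17 %, under 0.5 of their own charge. At that fraction in the flask, s gave me an excess of >99.9 %.

**The flask**

6. The forecast said yes with a top of 99.9 %, reasoning that the “excess should therefore approach” its limit.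

7. The flask answered yes, and its excess topped out at 100 %.

    free catalyst + left-handed substrate ⇌ catalyst intermediate A (K = 4.10 M⁻¹, k = 1000 M⁻¹ s⁻¹)
    free catalyst + right-handed substrate ⇌ catalyst intermediate B (K = 0.790 M⁻¹, k = 1600 M⁻¹ s⁻¹)
    partner + catalyst intermediate A → free catalyst + left-handed product (k = 310 M⁻¹ s⁻¹)
    partner + precatalyst → free catalyst + spent reagent (k = 2.00 M⁻¹ s⁻¹)
    partner + catalyst intermediate B → free catalyst + right-handed product (k = 110 M⁻¹ s⁻¹)
    gas ⇌ partner, rate k6*(csat - [partner]) (kL = 44.0 s⁻¹)

8. The excess in the flask reached 80 % at 1.80 min with 42.2 % of right-handed substrate left, against my 42.0 %; at 12.0 min, 2.22 % remained. In alder at 4.00 min, right-handed substrate read 38 %, so s gave 1.21 % of left-handed substrate, and the reading was 1 %.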